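**Retrosynthetic overview**
1. Target (1R,8Z) ⇐ asymmetric transfer hydrogenation of the macrocyclic aryl ketone, done last on the free triphenol ⇐ O-demethylation of ring B.
2. Macrocycle ⇐ intramolecular diaryl ether C–O bond between a free resorcinol oxygen of ring A and the C–Br carbon of ring B (para to the ketone, between two OMe groups).
3. Open-chain bromide ⇐ Z-selective cross-metathesis (C8=C9) of a ring A heptenyl-resorcinol with a ring B nonenyl ketone.
4. Ring A olefin ⇐ 5-bromoresorcinol + hepta-1,6-diene (hydroboration, B-alkyl Suzuki); ring B olefin ⇐ 4-bromo-3,5-dimethoxybenzoic acid + 8-bromooct-1-ene (acid chloride, Grignard acylation).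
5. Ring order: aromatic rings A and B are bought; the 22-membered ring is the only ring formed, by the C–O closure.

Assumption: the chain is numbered C1 (benzylic carbon on ring B) to C14 (benzylic CH2 on ring A); ring A is the resorcinol-derived ring; the SMILES is read as (1R) and (8Z).

**Route**

Step 1
Reactants: 1 5-bromobenzene-1,3-diol (5-bromoresorcinol); 2 hepta-1,6-diene
Product: 4 5-(hept-6-en-1-yl)benzene-1,3-diol, via 9-(hept-6-en-1-yl)-9-borabicyclo[3.3.1]nonane 3 (not isolated)
Conditions: 2 (5 equiv), 9-BBN-H (1.3 equiv), THF, 0 °C → rt; excess 2 evaporated; then 1, Pd(OAc)2 (2 mol%), SPhos (4 mol%), K3PO4 (3 M aq, 4 equiv), THF, 65 °C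
Reagents that add atoms: none
Why: Anti-Markovnikov hydroboration of one terminal olefin of the excess diene followed by B-alkyl Suzuki–Miyaura coupling joins C14 to ring A; the aqueous phosphate medium tolerates the free phenols, and SPhos speeds oxidative addition into the electron-rich bromide and suppresses beta-hydride elimination.

Step 2
Reactants: 5 4-bromo-3,5-dimethoxybenzoic acid; 6 8-bromooct-1-ene
Product: 9 1-(4-bromo-3,5-dimethoxyphenyl)non-8-en-1-one, via 4-bromo-3,5-dimethoxybenzoyl chloride 7 (not isolated), via oct-7-en-1-ylmagnesium bromide 8 (not isolated)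
Conditions: 5, (COCl)2, DMF (cat.), CH2Cl2, rt, then evaporate; 6, Mg, THF, 40 °C; combine, Fe(acac)3 (3 mol%), THF, −78 °C, 15 min
Reagents that add atoms: none
Why: Iron-catalysed acylation of an alkyl Grignard reagent by an acid chloride (Kumada-type acyl cross-coupling) is complete within minutes at −78 °C, faster than over-addition to the ketone or any reaction at the hindered aryl bromide, so the C1–C2 bond and the ketone oxidation level are set in one operation.

Step 3
Reactants: 4 5-(hept-6-en-1-yl)benzene-1,3-diol (3 equiv); 9 1-(4-bromo-3,5-dimethoxyphenyl)non-8-en-1-one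
Product: 10 (8Z)-1-(4-bromo-3,5-dimethoxyphenyl)-14-(3,5-dihydroxyphenyl)tetradec-8-en-1-one
Conditions: cyclometalated Ru nitrato complex Ru(NO3)(=CH-C6H4-2-OiPr)[1-(1-adamantyl)-3-(2,6-iPr2C6H3)imidazolidin-2-ylidene − H, Ru–C bond at adamantyl C2] (5 mol%), THF (0.5 M), 35 °C, static vacuum, 12 h
Reagents that add atoms: none
Why: Z-selective olefin cross-metathesis, in which the chelating N-adamantyl carbene forces side-bound metallacyclobutanes with both substituents turned away from the N-aryl group so that the kinetic product is the Z-olefin (about 9:1 expected); excess 4 and removal of ethene drive conversion of 9, the neutral catalyst tolerates ketone, aryl bromide and hydroxyl groups, and the three olefin products differ by two hydroxyl groups each and separate easily.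

Step 4
Reactants: 10 (8Z)-1-(4-bromo-3,5-dimethoxyphenyl)-14-(3,5-dihydroxyphenyl)tetradec-8-en-1-one
Product: 11 macrocyclic keto diaryl ether (22-membered): ring B = 3,5-dimethoxy-1,4-phenylene carrying the C1 ketone at C1′ plus the ether oxygen at C4′; ring A = 5-hydroxy-1,3-phenylene carrying the ether oxygen plus C14; bridge = (8Z)-1-oxotetradec-8-ene-1,14-diyl
Conditions: Pd(OAc)2 (10 mol%), Me4tBuXPhos (15 mol%), K3PO4 (3 equiv), toluene, 100 °C; 10 added by syringe pump over 12 h (final 2 mM), then 2 h
Reagents that add atoms: none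
Why: Proposed new method: palladium-catalysed macro-O-arylation, closing a large diaryl ether ring by C–O reductive elimination at palladium on an unprotected resorcinol (to my knowledge not yet shown for a macrocyclisation; the closest known reaction type is the intermolecular Buchwald–Hartwig diaryl ether coupling of hindered aryl bromides, and known ring closures of this kind use copper-mediated Ullmann or SNAr chemistry): zerovalent palladium inserts quickly into the electron-poor C–Br bond even at sub-millimolar concentration, the tethered phenoxide then replaces bromide on palladium in a unimolecular step that slow addition favours over chain growth, and the normally slow C–O reductive elimination is accelerated by the para-acyl group, the two ortho-methoxy groups and the bulky biarylphosphine, while the two hydroxyls of ring A are equivalent (either gives the same ring) and the ketone enolate cannot reach the para-bound palladium.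

Step 5
Reactants: 11 macrocyclic keto diaryl ether (ring B dimethyl ether)
Product: 12 macrocyclic triphenol ketone: as 11 but ring B = 3,5-dihydroxy-1,4-phenylene
Conditions: BBr3 (6 equiv), 2,6-di-tert-butyl-4-methylpyridine (1.5 equiv), CH2Cl2, −78 → 0 °C, 3 h; MeOH then H2O
Reagents that add atoms: none
Why: Lewis-acid ether cleavage (BBr3 demethylation) removes both methyl groups by bromide attack on the boron-activated O–CH3; it is done at the ketone stage because a benzylic alcohol para to an aryloxy group would ionise, the diaryl ether is inert, and low temperature plus the hindered pyridine keep HBr away from the Z-olefin.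

Step 6
Reactants: 12 macrocyclic triphenol ketone
Product: 13 target (1R,8Z)-alcohol: as 12 but C1 is the (R)-configured CH(OH)
Conditions: RuCl[(R,R)-TsDPEN](p-cymene) (2 mol%), HCO2H/Et3N (5:2), EtOAc, 40 °C, 24 h
Reagents that add atoms: none
Why: Noyori–Ikariya asymmetric transfer hydrogenation, in which the (R,R)-TsDPEN ruthenium hydride delivers hydride to the Si face of the aryl n-alkyl ketone through the six-membered outer-sphere transition state held by the aryl/p-cymene CH–π contact, giving the (R)-benzylic alcohol as for acetophenone-type ketones, while the free phenols and the isolated Z-olefin are untouched.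

**Compound list**
1 | 5-bromobenzene-1,3-diol | Oc1cc(O)cc(Br)c1 | starting material
2 | hepta-1,6-diene | C=CCCCC=C | starting material
3 | 9-(hept-6-en-1-yl)-9-borabicyclo[3.3.1]nonane | C=CCCCCCB1C2CCCC1CCC2 | intermediate
4 | 5-(hept-6-en-1-yl)benzene-1,3-diol | C=CCCCCCc1cc(O)cc(O)c1 | intermediate
5 | 4-bromo-3,5-dimethoxybenzoic acid | COc1cc(C(=O)O)cc(OC)c1Br | starting material
6 | 8-bromooct-1-ene | C=CCCCCCCBr | starting material
7 | 4-bromo-3,5-dimethoxybenzoyl chloride | COc1cc(C(Cl)=O)cc(OC)c1Br | intermediate
8 | oct-7-en-1-ylmagnesium bromide | C=CCCCCCC[Mg]Br | intermediate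
9 | 1-(4-bromo-3,5-dimethoxyphenyl)non-8-en-1-one | C=CCCCCCCC(=O)c1cc(OC)c(Br)c(OC)c1 | intermediate
10 | (8Z)-1-(4-bromo-3,5-dimethoxyphenyl)-14-(3,5-dihydroxyphenyl)tetradec-8-en-1-one | COc1cc(cc(OC)c1Br)C(=O)CCCCCC/C=C\CCCCCc1cc(O)cc(O)c1 | intermediate
11 | macrocyclic keto diaryl ether, ring B 3,5-dimethoxy, ring A 5-hydroxy, (8Z)-1-oxotetradec-8-ene-1,14-diyl bridge | Oc1cc2cc(c1)Oc1c(OC)cc(cc1OC)C(=O)CCCCCC/C=C\CCCCC2 | intermediate
12 | macrocyclic triphenol ketone, ring B 3,5-dihydroxy, otherwise as 11 | Oc1cc2cc(c1)Oc1c(O)cc(cc1O)C(=O)CCCCCC/C=C\CCCCC2 | intermediate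
13 | (1R,8Z)-macrocyclic benzylic alcohol, CNP0316989.2 | Oc1cc2cc(c1)Oc1c(O)cc(cc1O)[C@H](O)CCCCCC/C=C\CCCCC2 | target

**Totals**
Total steps: 6. Longest linear sequence: 5 (steps 1, 3, 4, 5, 6; or 2, 3, 4, 5, 6).

**Three steps most likely to fail**

Risk 1, step 4 (the proposed new macro-O-arylation): the likely failures are oligomerisation or catalyst death at millimolar dilution. The fallback uses known chemistry and reverses the order of the two ring-defining bonds. It sets out from 4 and 9. Intermolecular palladium-catalysed diaryl ether coupling under its established concentrated conditions (Pd(OAc)2, Me4tBuXPhos, K3PO4, toluene, 100 °C, 0.3 M, 3 equiv of 4 so that only one hydroxyl reacts) gives 1-{4-[3-(hept-6-en-1-yl)-5-hydroxyphenoxy]-3,5-dimethoxyphenyl}non-8-en-1-one F5. Z-selective ring-closing metathesis of this diene with the ruthenium nitrato complex of step 3 (7.5 mol%, 1,2-dichloroethane, 60 °C, 3 mM, static vacuum) then closes the 22-membered ring. The fallback comes back to the route at 11.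

Risk 2, step 3 (cross-metathesis): the likely failures are a statistical product mixture, an eroded Z:E ratio, or loss of the catalyst to the free phenols. The fallback is a Z-selective Wittig olefination; it sets out from 9 and 1. Lemieux–Johnson cleavage of 9 (OsO4 cat., NaIO4, 2,6-lutidine, dioxane/H2O) gives 8-(4-bromo-3,5-dimethoxyphenyl)-8-oxooctanal F1. Hydroboration of 6-chlorohex-1-ene with 9-BBN-H gives 9-(6-chlorohexyl)-9-borabicyclo[3.3.1]nonane F2, used in the flask. Suzuki coupling of F2 with 1 under the step 1 conditions gives 5-(6-chlorohexyl)benzene-1,3-diol F3. PPh3 and NaI in MeCN at reflux give [6-(3,5-dihydroxyphenyl)hexyl]triphenylphosphonium iodide F4. Deprotonation of F4 with NaN(SiMe3)2 (3.1 equiv, THF, −78 °C; two equivalents for the phenols, one for the ylide) and addition of F1 gives the salt-free, non-stabilised ylide olefination at the aldehyde only. The fallback comes back to the route at 10.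

Risk 3, step 5 (demethylation): the likely failure is HBr addition to, or isomerisation of, the Z-olefin. The fallback changes the protecting group so that boron tribromide never meets an olefin; it sets out from 5. Demethylation of 5 before any olefin is present (BBr3, CH2Cl2, 0 °C → rt) gives 4-bromo-3,5-dihydroxybenzoic acid F6, which is also a catalogue chemical. BnBr and K2CO3 in DMF give benzyl 3,5-bis(benzyloxy)-4-bromobenzoate F7. AlMe3 and MeNH(OMe)·HCl in CH2Cl2 give 3,5-bis(benzyloxy)-4-bromo-N-methoxy-N-methylbenzamide F8. Grignard reagent 8 (THF, 0 °C) gives 1-[3,5-bis(benzyloxy)-4-bromophenyl]non-8-en-1-one F9. Cross-metathesis with 4 as in step 3 gives (8Z)-1-[3,5-bis(benzyloxy)-4-bromophenyl]-14-(3,5-dihydroxyphenyl)tetradec-8-en-1-one F10. Ring closure as in step 4 gives the macrocyclic bis(benzyl ether) ketone F11. BCl3 with pentamethylbenzene (CH2Cl2, −78 °C) then removes both benzyl groups, and the fallback comes back to the route at 12.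

**Further compounds**
F1 | step 3 | 8-(4-bromo-3,5-dimethoxyphenyl)-8-oxooctanal | COc1cc(cc(OC)c1Br)C(=O)CCCCCCC=O
F2 | step 3 | 9-(6-chlorohexyl)-9-borabicyclo[3.3.1]nonane | ClCCCCCCB1C2CCCC1CCC2
F3 | step 3 | 5-(6-chlorohexyl)benzene-1,3-diol | Oc1cc(O)cc(CCCCCCCl)c1
F4 | step 3 | [6-(3,5-dihydroxyphenyl)hexyl]triphenylphosphonium iodide | Oc1cc(O)cc(CCCCCC[P+](c2ccccc2)(c2ccccc2)c2ccccc2)c1.[I-]
F5 | step 4 | 1-{4-[3-(hept-6-en-1-yl)-5-hydroxyphenoxy]-3,5-dimethoxyphenyl}non-8-en-1-one | C=CCCCCCc1cc(O)cc(Oc2c(OC)cc(cc2OC)C(=O)CCCCCCC=C)c1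
F6 | step 5 | 4-bromo-3,5-dihydroxybenzoic acid | Oc1cc(cc(O)c1Br)C(=O)O
F7 | step 5 | benzyl 3,5-bis(benzyloxy)-4-bromobenzoate | O=C(OCc1ccccc1)c1cc(OCc2ccccc2)c(Br)c(OCc2ccccc2)c1
F8 | step 5 | 3,5-bis(benzyloxy)-4-bromo-N-methoxy-N-methylbenzamide | CON(C)C(=O)c1cc(OCc2ccccc2)c(Br)c(OCc2ccccc2)c1
F9 | step 5 | 1-[3,5-bis(benzyloxy)-4-bromophenyl]non-8-en-1-one | C=CCCCCCCC(=O)c1cc(OCc2ccccc2)c(Br)c(OCc2ccccc2)c1
F10 | step 5 | (8Z)-1-[3,5-bis(benzyloxy)-4-bromophenyl]-14-(3,5-dihydroxyphenyl)tetradec-8-en-1-one | Oc1cc(O)cc(CCCCC/C=C\CCCCCCC(=O)c2cc(OCc3ccccc3)c(Br)c(OCc3ccccc3)c2)c1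
F11 | step 5 | macrocyclic bis(benzyl ether) ketone, as 11 with OBn in place of OMe | Oc1cc2cc(c1)Oc1c(OCc3ccccc3)cc(cc1OCc1ccccc1)C(=O)CCCCCC/C=C\CCCCC2
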